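Follow one molecule of starting material, not the concentration, and ask for its chance per minute of becoming target.

| setting | cedar | birch | maple | elm | oak |
|---|---|---|---|---|---|
| starting material | 50.0 mM | 30.0 mM | 50.0 mM | 150 mM | 150 mM |
| partner | 125 mM | 105 mM | 125 mM | 125 mM | 125 mM |
| catalyst | 0.100 mM | 0.100 mM | 0.0500 mM | 0.100 mM | 0.200 mM |
| time |  |  |  |  | 7.4 min |

- cedar run (time / min: [target] / mM): 0.56: 1.94; 1.7: 5.53; 3.3: 9.60; 5.2: 14.23; 7.4: 19.14
- birch run (time / min: [target] / mM): 0.56: 1.35; 1.7: 3.04; 3.3: 5.70; 5.2: 9.05; 7.4: 11.85
- maple run (time / min: [target] / mM): 0.56: 1.27; 1.7: 2.83; 3.3: 4.71; 5.2: 7.72; 7.4: 10.70
- elm run (time / min: [target] / mM): 0.56: 4.61; 1.7: 14.20; 3.3: 26.66; 5.2: 40.32; 7.4: 54.01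

(standard deviation of a reading: 0.2 mM)

1. order of the initial rate in [catalyst], near the charge of the cedar run, the rate being that where two percent of its starting material are target
2. order of the initial rate in [starting material], near the charge of the cedar run, the rate being that where two percent of its starting material are target (one fixed amount of target, the same in the runs compared)
3. the birch run starts with 20.0 mM less of starting material and of partner than the cedar run, and with no target. Compared where both hold the same amount of starting material, once fifteen percent of what the birch run was charged with has turned into target, is the birch run faster, slower or alike (within a tenth)?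
4. target in the oak run at 7.4 min, as a share of the starting material charged

- Overall: starting material + partner -> target, with catalyst as catalyst.
- Constant volume, constant temperature.
- A reading of a species includes what of it is bound.
- "The second partner" is partner.
- An order is taken over about fifteen percent of the charge, up and down.

Call that chance the hazard: the natural logarithm of charge over what is left, divided by time. Read it at the last reading of each run. Elm has turned 36.0% of its charge by 7.4 min, so its hazard is 0.0603 min⁻¹. Cedar gives 0.0652 min⁻¹ and birch 0.0679 min⁻¹. Maple holds half the catalyst of cedar and gives 0.0325 min⁻¹, half the cedar hazard. So take the catalyst order as 1.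

Oak is elm with twice the catalyst. Solve it at two extremes.

First extreme: fixed hazard (pseudo-first-order). The charge does not matter, doubled catalyst doubles the hazard, and the share left in elm is squared. Oak then turns 59.0%.

Second extreme: fixed rate (zero-order in starting material). Target grows evenly, so oak turns 72.0%. Here the hazard at 150 mM of charge would be a third of that at 50.0 mM.

Now hold the readings against these. Elm's hazard is 0.925 of cedar's, which is close to the first extreme, so commit to oak near 59.0%. That ratio, averaged over the range of charges, gives an order in starting material of 0.929.

The forecast gives catalyst order 1, order in starting material 0.85, birch alike and oak 59%. Its order is lower than the 0.929 reckoned here, and it rests on this reading: “This indicates mild saturation”.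

The flask gives catalyst order 1.0, order in starting material 1.1, birch alike and oak 58.9%.

    catalyst + partner ⇌ catalyst-reagent complex, settled at all times (30.90 L mol⁻¹)
    catalyst-reagent complex + starting material → target + catalyst (3378 L mol⁻¹ min⁻¹)
    starting material + partner ⇌ idle substrate-reagent adduct, settled at all times (29.20 L mol⁻¹)
    2 starting material ⇌ idle substrate dimer, settled at all times (12.80 L mol⁻¹)

Doubled, elm's hazard 0.0603 min⁻¹ puts oak at 59.0%, and the flask holds 58.9%. Halved, it puts a quarter of maple's charge at 9.54 min, and the maple run got there sooner, in 9.03 min. The order is where the numbers part. In the cedar run, the pairing of starting material with partner to the idle substrate-reagent adduct raises the apparent order in starting material to 1.1, from 0.72 without that pairing.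

The data are calculated for substances that don't exist, and the scatter is random.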